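**Retrosynthetic overview**
1. Target 18 ⇐ silyl ether 17 ⇐ one Pd step that joins alkenyl iodide 13, diene 15 and hydrogen carbonate, forming the C(sp2)–CH2 bond and the C1–O bond (the only stereocentre).
2. Iodide 13 ⇐ Cu-catalysed carbomagnesiation of propargyl alcohol 8 with homoallyl Grignard 9, iodine quench (sets 3Z).
3. Grignard 9 ⇐ bromide 7 ⇐ alcohol 6 ⇐ Zr-catalysed methylalumination of alkyne 3, then ethylene oxide (sets 7E) ⇐ dihydro-β-ionone 1.
4. Diene 15 ⇐ 4-bromofuran-2(5H)-one 14 by Stille vinylation.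
5. Rings: none is formed; the cyclohexene is bought in 1 and the butenolide in 14.

Assumption: 1, 8 and 14 are bought; the sense of induction of the new step 7 cannot be predicted and is checked on the first run (Mosher ester), with the t-BuPHOX enantiomer chosen by that trial.

**Step 1**
Reactants: 1 4-(2,6,6-trimethylcyclohex-1-en-1-yl)butan-2-one
Product: 3 2-(but-3-yn-1-yl)-1,3,3-trimethylcyclohex-1-ene, via enol phosphate 2 (not isolated)
Conditions: LDA (1.05 equiv), THF, −78 °C; ClP(O)(OEt)2, −78 → 23 °C; then LDA (2.3 equiv), −78 → 23 °C; H2O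
Reagents that add atoms: none
Why: Negishi methyl ketone → terminal alkyne conversion; kinetic deprotonation at the methyl group, O-phosphorylation and base-induced elimination of phosphate, no stereocentre involved.

**Step 2**
Reactants: 3 2-(but-3-yn-1-yl)-1,3,3-trimethylcyclohex-1-ene
Product: 6 (3E)-4-methyl-6-(2,6,6-trimethylcyclohex-1-en-1-yl)hex-3-en-1-ol, via alkenylalane 4 (not isolated), via lithium alanate 5 (not isolated)
Conditions: Me3Al (2 equiv), Cp2ZrCl2 (0.25 equiv), CH2Cl2, 0 → 23 °C; evaporate, hexane; n-BuLi (1 equiv), THF, −30 °C; ethylene oxide (3 equiv), −30 → 23 °C; aq. HCl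
Reagents that add atoms: trimethylaluminium C[Al](C)C; ethylene oxide C1CO1
Why: Negishi Zr-catalysed carboalumination adds Me–Al syn across the terminal alkyne (Me to the internal carbon), and the alkenyl alanate opens the epoxide with retention, which fixes the E trisubstituted alkene.

**Step 3**
Reactants: 6 (3E)-4-methyl-6-(2,6,6-trimethylcyclohex-1-en-1-yl)hex-3-en-1-ol
Product: 7 2-[(3E)-6-bromo-3-methylhex-3-en-1-yl]-1,3,3-trimethylcyclohex-1-ene
Conditions: CBr4, PPh3, CH2Cl2, 0 °C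
Reagents that add atoms: tetrabromomethane BrC(Br)(Br)Br
Why: Appel bromination of a primary alcohol under neutral conditions that leave both alkenes untouched.

**Step 4**
Reactants: 7 2-[(3E)-6-bromo-3-methylhex-3-en-1-yl]-1,3,3-trimethylcyclohex-1-ene; 8 prop-2-yn-1-ol
Product: 12 (2Z,5E)-2-(iodomethylidene)-6-methyl-8-(2,6,6-trimethylcyclohex-1-en-1-yl)oct-5-en-1-ol, via Grignard reagent 9 (not isolated), via propargyl alkoxide 10 (not isolated), via alkenylmagnesium adduct 11 (not isolated)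
Conditions: 7, Mg, THF, 40 °C; 8, i-PrMgCl (1.0 equiv), THF, −20 °C; combine (9 1.2 equiv), CuI (15 mol%), −10 → 23 °C; then I2, THF, −40 → 0 °C; aq. NH4Cl/Na2S2O3
Reagents that add atoms: iodine II
Why: Duboudin–Jousseaume Cu-catalysed carbomagnesiation of the propargyl alkoxide puts the alkyl group on C2 and magnesium on C3 cis to CH2O (five-membered chelate), and iodinolysis with retention gives the Z iodoalkene that becomes the 3Z alkene of the target.

**Step 5**
Reactants: 12 (2Z,5E)-2-(iodomethylidene)-6-methyl-8-(2,6,6-trimethylcyclohex-1-en-1-yl)oct-5-en-1-ol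
Product: 13 tert-butyl{[(2Z,5E)-2-(iodomethylidene)-6-methyl-8-(2,6,6-trimethylcyclohex-1-en-1-yl)oct-5-en-1-yl]oxy}dimethylsilane
Conditions: TBSCl, imidazole, CH2Cl2, 23 °C
Reagents that add atoms: tert-butyldimethylsilyl chloride CC(C)(C)[Si](C)(C)Cl
Why: Standard silylation; it blocks the cis hydroxyl, which would otherwise capture the allyl-palladium of step 7 intramolecularly to a dihydropyran.

**Step 6**
Reactants: 14 4-bromofuran-2(5H)-one
Product: 15 4-ethenylfuran-2(5H)-one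
Conditions: Bu3SnCH=CH2 (1.1 equiv), Pd(PPh3)4 (3 mol%), BHT (1 mol%), toluene, 80 °C; kept as a cold stock solution
Reagents that add atoms: tributyl(vinyl)stannane C=C[Sn](CCCC)(CCCC)CCCC
Why: Stille coupling of a β-bromo enoate under neutral conditions that spare the base-sensitive lactone.

**Step 7**
Reactants: 13 tert-butyl{[(2Z,5E)-2-(iodomethylidene)-6-methyl-8-(2,6,6-trimethylcyclohex-1-en-1-yl)oct-5-en-1-yl]oxy}dimethylsilane; 15 4-ethenylfuran-2(5H)-one
Product: 17 4-[(1R,3Z,7E)-4-({[tert-butyl(dimethyl)silyl]oxy}methyl)-1-hydroxy-8-methyl-10-(2,6,6-trimethylcyclohex-1-en-1-yl)deca-3,7-dien-1-yl]furan-2(5H)-one, via hydrogen carbonate ester 16 (not isolated)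
Conditions: Pd2(dba)3·CHCl3 (2.5 mol%), t-BuPHOX (6 mol%, the enantiomer that gives the (R)-carbinol), KHCO3 (3 equiv), 15 (2.5 equiv), THF/H2O 10:1, 40 °C, degassed
Reagents that add atoms: potassium hydrogen carbonate [K+].OC([O-])=O
Why: Proposed new method: enantioselective Pd-catalysed three-component 1,2-alkenyl-hydroxylation of a conjugated diene – Pd(0)/PHOX adds oxidatively to the C–I bond of 13 with retention of the Z geometry, the alkenyl–Pd inserts the terminal vinyl of 15 (alkenyl to CH2) to give an η3-allyl-Pd spanning C1′–C4–C3 of the butenolide whose faces equilibrate through the O-bound Pd dienolate, and outer-sphere attack of hydrogen carbonate at C1′ (the terminus remote from the carbonyl, restoring the conjugated butenolide) forms the C–O bond and sets (R) under ligand control before 16 loses CO2; the closest known reaction types are the Heck/π-allyl heteroannulation and carboamination of 1,3-dienes with vinylic iodides and the Pd-catalysed asymmetric allylic hydroxylation with hydrogen carbonate as hydroxide surrogate.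

**Step 8**
Reactants: 17 4-[(1R,3Z,7E)-4-({[tert-butyl(dimethyl)silyl]oxy}methyl)-1-hydroxy-8-methyl-10-(2,6,6-trimethylcyclohex-1-en-1-yl)deca-3,7-dien-1-yl]furan-2(5H)-one
Product: 18 4-[(1R,3Z,7E)-1-hydroxy-4-(hydroxymethyl)-8-methyl-10-(2,6,6-trimethylcyclohex-1-en-1-yl)deca-3,7-dien-1-yl]furan-2(5H)-one
Conditions: HF·pyridine, THF/pyridine, 0 → 23 °C
Reagents that add atoms: none
Why: Fluoride desilylation of a primary allylic TBS ether under mildly acidic conditions that leave the butenolide, the carbinol stereocentre and the alkenes unchanged.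

**Compound list**
1 | 4-(2,6,6-trimethylcyclohex-1-en-1-yl)butan-2-one (dihydro-β-ionone) | CC1=C(CCC(C)=O)C(C)(C)CCC1 | starting material
2 | diethyl 4-(2,6,6-trimethylcyclohex-1-en-1-yl)but-1-en-2-yl phosphate (enol phosphate; not isolated) | CC1=C(CCC(=C)OP(=O)(OCC)OCC)C(C)(C)CCC1 | intermediate
3 | 2-(but-3-yn-1-yl)-1,3,3-trimethylcyclohex-1-ene | CC1=C(CCC#C)C(C)(C)CCC1 | intermediate
4 | dimethyl[(1E)-2-methyl-4-(2,6,6-trimethylcyclohex-1-en-1-yl)but-1-en-1-yl]alane (not isolated) | CC1=C(CC/C(C)=C/[Al](C)C)C(C)(C)CCC1 | intermediate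
5 | lithium butyl(dimethyl)[(1E)-2-methyl-4-(2,6,6-trimethylcyclohex-1-en-1-yl)but-1-en-1-yl]alanate (not isolated) | [Li+].CC1=C(CC/C(C)=C/[Al-](C)(C)CCCC)C(C)(C)CCC1 | intermediate
6 | (3E)-4-methyl-6-(2,6,6-trimethylcyclohex-1-en-1-yl)hex-3-en-1-ol | CC1=C(CC/C(C)=C/CCO)C(C)(C)CCC1 | intermediate
7 | 2-[(3E)-6-bromo-3-methylhex-3-en-1-yl]-1,3,3-trimethylcyclohex-1-ene | CC1=C(CC/C(C)=C/CCBr)C(C)(C)CCC1 | intermediate
8 | prop-2-yn-1-ol | C#CCO | starting material
9 | [(3E)-4-methyl-6-(2,6,6-trimethylcyclohex-1-en-1-yl)hex-3-en-1-yl]magnesium bromide (not isolated) | CC1=C(CC/C(C)=C/CC[Mg]Br)C(C)(C)CCC1 | intermediate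
10 | chloromagnesium prop-2-yn-1-olate (not isolated) | C#CCO[Mg]Cl | intermediate
11 | [(1Z,4E)-2-(chloromagnesiooxymethyl)-5-methyl-7-(2,6,6-trimethylcyclohex-1-en-1-yl)hepta-1,4-dien-1-yl]magnesium bromide (not isolated) | CC1=C(CC/C(C)=C/CC/C(=C/[Mg]Br)CO[Mg]Cl)C(C)(C)CCC1 | intermediate
12 | (2Z,5E)-2-(iodomethylidene)-6-methyl-8-(2,6,6-trimethylcyclohex-1-en-1-yl)oct-5-en-1-ol | CC1=C(CC/C(C)=C/CC/C(=C/I)CO)C(C)(C)CCC1 | intermediate
13 | tert-butyl{[(2Z,5E)-2-(iodomethylidene)-6-methyl-8-(2,6,6-trimethylcyclohex-1-en-1-yl)oct-5-en-1-yl]oxy}dimethylsilane | CC1=C(CC/C(C)=C/CC/C(=C/I)CO[Si](C)(C)C(C)(C)C)C(C)(C)CCC1 | intermediate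
14 | 4-bromofuran-2(5H)-one | BrC1=CC(=O)OC1 | starting material
15 | 4-ethenylfuran-2(5H)-one | C=CC1=CC(=O)OC1 | intermediate
16 | (1R,3Z,7E)-4-({[tert-butyl(dimethyl)silyl]oxy}methyl)-8-methyl-1-(5-oxo-2,5-dihydrofuran-3-yl)-10-(2,6,6-trimethylcyclohex-1-en-1-yl)deca-3,7-dien-1-yl hydrogen carbonate (not isolated) | CC1=C(CC/C(C)=C/CC/C(=C/C[C@@H](OC(=O)O)C2=CC(=O)OC2)CO[Si](C)(C)C(C)(C)C)C(C)(C)CCC1 | intermediate
17 | 4-[(1R,3Z,7E)-4-({[tert-butyl(dimethyl)silyl]oxy}methyl)-1-hydroxy-8-methyl-10-(2,6,6-trimethylcyclohex-1-en-1-yl)deca-3,7-dien-1-yl]furan-2(5H)-one | CC1=C(CC/C(C)=C/CC/C(=C/C[C@@H](O)C2=CC(=O)OC2)CO[Si](C)(C)C(C)(C)C)C(C)(C)CCC1 | intermediate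
18 | 4-[(1R,3Z,7E)-1-hydroxy-4-(hydroxymethyl)-8-methyl-10-(2,6,6-trimethylcyclohex-1-en-1-yl)deca-3,7-dien-1-yl]furan-2(5H)-one | CC1=C(CC/C(C)=C/CC/C(=C/C[C@@H](O)C2=CC(=O)OC2)CO)C(C)(C)CCC1 | target

**Totals**
Total steps: 8. Longest linear sequence: 7 (steps 1, 2, 3, 4, 5, 7, 8).

**Steps most likely to fail**

Step 7 (the proposed new reaction). The risks are β-hydride elimination to the conjugated triene, attack at C3 instead of C1′, low enantioselectivity and polymerisation of 15. The fallback uses known chemistry, sets out from 13 and comes back at 17. Commercial furan-3-carbaldehyde is converted by Corey–Chaykovsky epoxidation (Me3S+ I−, KOH) into racemic 2-(furan-3-yl)oxirane F1. Jacobsen hydrolytic kinetic resolution (the Co-salen antipode that spares the S oxirane, (S,S) by analogy with styrene oxide; 0.55 equiv H2O) leaves (S)-2-(furan-3-yl)oxirane F2. Iodide 13 is lithiated (t-BuLi, Et2O, −78 °C), transmetalated (MgBr2·OEt2) and added with CuI (10 mol%) to the CH2 terminus of F2. This gives (1R,3Z,7E)-4-({[tert-butyl(dimethyl)silyl]oxy}methyl)-1-(furan-3-yl)-8-methyl-10-(2,6,6-trimethylcyclohex-1-en-1-yl)deca-3,7-dien-1-ol F3, with the stereocentre taken from the resolved epoxide. Photo-oxygenation (O2, rose bengal, hν, i-Pr2NEt, CH2Cl2, −78 °C) gives the 5-hydroxybutenolide 4-[(1R,3Z,7E)-4-({[tert-butyl(dimethyl)silyl]oxy}methyl)-1-hydroxy-8-methyl-10-(2,6,6-trimethylcyclohex-1-en-1-yl)deca-3,7-dien-1-yl]-5-hydroxyfuran-2(5H)-one F4. NaBH4 (EtOH, 0 °C; then dilute HCl) reduces the masked aldehyde and relactonises to 17. This fallback does not need 15.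

Step 4. The carbomagnesiation is well known for simple Grignard reagents; with the valuable homoallyl reagent 9, deprotonation of the alkyne C–H and homocoupling may lower the yield. The fallback sets out from 7 and comes back at 12. Bromide 7 is alkynylated with lithium acetylide–ethylenediamine (DMSO, 10 °C) to 1,3,3-trimethyl-2-[(3E)-3-methyloct-3-en-7-yn-1-yl]cyclohex-1-ene F5. Rh-catalysed silylformylation (Me2PhSiH, CO 20 bar, Rh4(CO)12, Et3N, toluene) places the formyl group on the internal carbon and silicon cis to it, giving (2Z,5E)-2-{[dimethyl(phenyl)silyl]methylidene}-6-methyl-8-(2,6,6-trimethylcyclohex-1-en-1-yl)oct-5-enal F6. NaBH4/CeCl3 gives (2Z,5E)-2-{[dimethyl(phenyl)silyl]methylidene}-6-methyl-8-(2,6,6-trimethylcyclohex-1-en-1-yl)oct-5-en-1-ol F7. Iododesilylation with retention (NIS, HFIP, 0 °C) returns 12; the electron-rich ring alkene may compete for iodine here.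

Step 6. The Stille coupling may be sluggish on the bromofuranone, and 15 is a polymerisable diene. The fallback sets out from 14 and comes back at 15. Sonogashira coupling of 14 with ethynyltrimethylsilane (PdCl2(PPh3)2, CuI, Et3N, THF) gives 4-[(trimethylsilyl)ethynyl]furan-2(5H)-one F8, which can be stored. KF/MeOH gives 4-ethynylfuran-2(5H)-one F9, and Lindlar semi-hydrogenation (quinoline, H2, EtOAc) releases 15 as a solution just before step 7.

**Further compounds**
F1 | step 7 | racemic 2-(furan-3-yl)oxirane | C1OC1c1ccoc1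
F2 | step 7 | (S)-2-(furan-3-yl)oxirane | C1[C@@H](O1)c1ccoc1
F3 | step 7 | (1R,3Z,7E)-4-({[tert-butyl(dimethyl)silyl]oxy}methyl)-1-(furan-3-yl)-8-methyl-10-(2,6,6-trimethylcyclohex-1-en-1-yl)deca-3,7-dien-1-ol | CC1=C(CC/C(C)=C/CC/C(=C/C[C@@H](O)c2ccoc2)CO[Si](C)(C)C(C)(C)C)C(C)(C)CCC1
F4 | step 7 | 4-[(1R,3Z,7E)-4-({[tert-butyl(dimethyl)silyl]oxy}methyl)-1-hydroxy-8-methyl-10-(2,6,6-trimethylcyclohex-1-en-1-yl)deca-3,7-dien-1-yl]-5-hydroxyfuran-2(5H)-one (C5 epimers) | CC1=C(CC/C(C)=C/CC/C(=C/C[C@@H](O)C2=CC(=O)OC2O)CO[Si](C)(C)C(C)(C)C)C(C)(C)CCC1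
F5 | step 4 | 1,3,3-trimethyl-2-[(3E)-3-methyloct-3-en-7-yn-1-yl]cyclohex-1-ene | CC1=C(CC/C(C)=C/CCC#C)C(C)(C)CCC1
F6 | step 4 | (2Z,5E)-2-{[dimethyl(phenyl)silyl]methylidene}-6-methyl-8-(2,6,6-trimethylcyclohex-1-en-1-yl)oct-5-enal | CC1=C(CC/C(C)=C/CC/C(=C/[Si](C)(C)c2ccccc2)C=O)C(C)(C)CCC1
F7 | step 4 | (2Z,5E)-2-{[dimethyl(phenyl)silyl]methylidene}-6-methyl-8-(2,6,6-trimethylcyclohex-1-en-1-yl)oct-5-en-1-ol | CC1=C(CC/C(C)=C/CC/C(=C/[Si](C)(C)c2ccccc2)CO)C(C)(C)CCC1
F8 | step 6 | 4-[(trimethylsilyl)ethynyl]furan-2(5H)-one | C[Si](C)(C)C#CC1=CC(=O)OC1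
F9 | step 6 | 4-ethynylfuran-2(5H)-one | C#CC1=CC(=O)OC1
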